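Retrosynthetic overview
- Numbering: C1–C5 is the pentyl chain, C6 and C9 are the two ring CH–O carbons, C7 is the ring carbinol, C8 the ring CH2, C10 the ester carbinol and C18=C19 the vinyl end. The oxolane (O, C6, C7, C8, C9) is the only ring and is closed in the final step.
- Enabling feature: on the oxolane, the C6–O(ring) bond and C7–OH are vicinal with pentyl cis to OH, C7–O is 1,3-syn to C9–O, and C9 is homoallylic to C6=C7. This is the retron of a cis-6,7-epoxide that the C9 hydroxyl first delivers and then opens at C6. The stearate on exocyclic C10 silences the only rival hydroxyl.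
- Disconnections near the ring: C6–O and C7–O come from a directed epoxidation/epoxide-opening cascade on an acyclic Z-homoallylic alcohol with two stereocentres. The Z C6=C7 bond comes from the alkyne, and C7–C8 from a hept-1-ynyl anion plus a terminal epoxide.
- Disconnections at C9/C10: the C10–O(acyl) bond comes from Mitsunobu inversion with stearic acid itself (erythro to threo, no protecting group). The C9/C10 pair comes from Sharpless kinetic resolution of the vinyl carbinol made from dec-9-enal.

Key step: step 7

Assumption: the acyl chain of the ester is read as the unbranched C18 group (octadecanoyl, stearoyl).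

Step 1
Reactants: 1 dec-9-en-1-ol
Product: 2 dec-9-enal
Conditions: TEMPO (10 mol %), PhI(OAc)2 (1.1 equiv), CH2Cl2, rt
Reagents that add atoms: none
Why: The oxoammonium-mediated (TEMPO/PhI(OAc)2) alcohol oxidation should stop at the aldehyde and leave the unactivated terminal alkene alone; no stereocentre is involved.

Step 2
Reactants: 2 dec-9-enal; 3 vinylmagnesium bromide
Product: 4 rac-dodeca-1,11-dien-3-ol
Conditions: THF, −78 °C to 0 °C; aq. NH4Cl
Reagents that add atoms: none
Why: Grignard 1,2-addition to an unhindered aldehyde should give the vinyl carbinol, and C10 is formed racemic on purpose because step 3 resolves it.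

Step 3
Reactants: 4 rac-dodeca-1,11-dien-3-ol
Product: 5 (1S)-1-[(2R)-oxiran-2-yl]dec-9-en-1-ol
Conditions: Ti(OiPr)4 (0.15 equiv), L-(+)-DIPT (0.2 equiv), TBHP (0.45 equiv, in decane), 4 Å molecular sieves, CH2Cl2, −20 °C
Reagents that add atoms: tert-butyl hydroperoxide, CC(C)(C)OO
Why: In this Sharpless kinetic resolution (Ti(OiPr)4/L-(+)-DIPT/TBHP epoxidation of a secondary allylic alcohol) the (S)-enantiomer of 4 should be epoxidised far faster than the (R)-enantiomer, which stays behind and is separated, with the tartrate choosing the alkene face (C9 = R) and the fast antipode (C10 = S, erythro), while the remote C18=C19 bond has no allylic hydroxyl and is not touched.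

Step 4
Reactants: 5 (1S)-1-[(2R)-oxiran-2-yl]dec-9-en-1-ol; 6 octadecanoic acid
Product: 7 (1R)-1-[(2R)-oxiran-2-yl]dec-9-en-1-yl octadecanoate
Conditions: PPh3 (1.5 equiv), DIAD (1.5 equiv), THF, 0 °C to rt
Reagents that add atoms: none
Why: In this Mitsunobu esterification stearate displaces the oxyphosphonium group at C10 by SN2 with inversion (10S to 10R, erythro to threo), so the acyl group of the target lands on O10 while O9 is still locked in the epoxide and no protecting group is needed.

Step 5
Reactants: 7 (1R)-1-[(2R)-oxiran-2-yl]dec-9-en-1-yl octadecanoate; 8 hept-1-yne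
Product: 10 (9R,10R)-9-hydroxynonadec-18-en-6-yn-10-yl octadecanoate, via hept-1-ynyllithium 9 (not isolated)
Conditions: 8, n-BuLi, THF, −78 °C; BF3·OEt2, −78 °C; then 7, −78 °C; pH 7 aqueous buffer at −78 °C
Reagents that add atoms: none
Why: In this Yamaguchi–Hirao alkynylation (BF3-assisted SN2 opening of a terminal epoxide by a lithium acetylide) attack at the unsubstituted C8 leaves the C9–O bond and its configuration untouched, and at −78 °C the acetylide should ignore the ester while O9 is held as a non-nucleophilic fluoroborate until the cold quench.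

Step 6
Reactants: 10 (9R,10R)-9-hydroxynonadec-18-en-6-yn-10-yl octadecanoate
Product: 11 (6Z,9R,10R)-9-hydroxynonadeca-6,18-dien-10-yl octadecanoate
Conditions: H2 (1 atm, stopped after 1 equiv), Pd/CaCO3 poisoned with Pb(OAc)2, quinoline, hexane/EtOAc, rt
Reagents that add atoms: none
Why: In this Lindlar semihydrogenation the alkyne is adsorbed much more strongly than the monosubstituted alkene on the poisoned palladium surface and takes up one equivalent of H2 by syn addition, which should give the Z-alkene needed for a cis-epoxide without touching a stereocentre.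

Step 7
Reactants: 11 (6Z,9R,10R)-9-hydroxynonadeca-6,18-dien-10-yl octadecanoate
Product: 13 (1R)-1-[(2R,4S,5S)-4-hydroxy-5-pentyloxolan-2-yl]dec-9-en-1-yl octadecanoate, via cis-6,7-epoxy alcohol 12 (not isolated)
Conditions: VO(acac)2 (5 mol %), TBHP (1.3 equiv, in decane), CH2Cl2, 0 °C to rt; then camphorsulfonic acid (10 mol %), 0 °C, same flask
Reagents that add atoms: tert-butyl hydroperoxide, CC(C)(C)OO
Why: O9–H of 11 exchanges onto the pentavalent vanadium centre formed from VO(acac)2 and TBHP, the co-bound tert-butylperoxo ligand passes one oxygen to C6=C7 inside a chair-like vanadate to give 12, and the sulfonic acid then protonates the epoxide so that the same O9–H attacks C6 from the rear and releases O7 as the free hydroxyl. The closest known reaction type is the hydroxyl-directed VO(acac)2/TBHP epoxidation of acyclic Z-homoallylic alcohols coupled to the acid-catalysed cyclisation of 3,4-epoxy alcohols to 3-hydroxyoxolanes. The oxolane closes in the 5-endo-tet mode with respect to the epoxide (C6–O9 bond), the 4-exo alternative at C7 being ruled out by oxetane strain. C7 is controlled by C9: in the chair the large C10-bearing substituent on C9 sits equatorial and allylic 1,3-strain of the Z-alkene keeps a C8–H bond in the alkene plane, so oxygen reaches the face that makes C7–O 1,3-syn to C9–O (7S). C6 is controlled by the Z geometry, which fixes the cis-epoxide as 6R,7S, and by the SN2 inversion on ring closure, which gives 6S, that is pentyl cis to the hydroxyl and trans to the C9 side chain. The step needs site selectivity between two alkenes, secured because only C6=C7 lies within reach of the vanadium-bound O9 while C18=C19 is remote from any hydroxyl, and it needs O9 rather than O10 to close the ring, secured by the stearate, which caps the only oxygen that could open the epoxide in a faster 5-exo mode at C7.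

Compound list
1 | dec-9-en-1-ol | C=CCCCCCCCCO | starting material
2 | dec-9-enal | C=CCCCCCCCC=O | intermediate
3 | vinylmagnesium bromide | C=C[Mg]Br | starting material
4 | rac-dodeca-1,11-dien-3-ol | C=CCCCCCCCC(O)C=C | intermediate
5 | (1S)-1-[(2R)-oxiran-2-yl]dec-9-en-1-ol (erythro; (2R,3S)-1,2-epoxydodec-11-en-3-ol) | C=CCCCCCCC[C@H](O)[C@H]1CO1 | intermediate
6 | octadecanoic acid (stearic acid) | OC(=O)CCCCCCCCCCCCCCCCC | starting material
7 | (1R)-1-[(2R)-oxiran-2-yl]dec-9-en-1-yl octadecanoate (threo) | C=CCCCCCCC[C@@H](OC(=O)CCCCCCCCCCCCCCCCC)[C@H]1CO1 | intermediate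
8 | hept-1-yne | C#CCCCCC | starting material
9 | hept-1-ynyllithium | [Li]C#CCCCCC | intermediate
10 | (9R,10R)-9-hydroxynonadec-18-en-6-yn-10-yl octadecanoate | C=CCCCCCCC[C@@H](OC(=O)CCCCCCCCCCCCCCCCC)[C@H](O)CC#CCCCCC | intermediate
11 | (6Z,9R,10R)-9-hydroxynonadeca-6,18-dien-10-yl octadecanoate | C=CCCCCCCC[C@@H](OC(=O)CCCCCCCCCCCCCCCCC)[C@H](O)C/C=C\CCCCC | intermediate
12 | (6R,7S,9R,10R)-6,7-epoxy-9-hydroxynonadec-18-en-10-yl octadecanoate (cis-6,7-epoxy alcohol) | C=CCCCCCCC[C@@H](OC(=O)CCCCCCCCCCCCCCCCC)[C@H](O)C[C@@H]1O[C@@H]1CCCCC | intermediate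
13 | (1R)-1-[(2R,4S,5S)-4-hydroxy-5-pentyloxolan-2-yl]dec-9-en-1-yl octadecanoate ((6S,7S,9R,10R)-6,9-epoxy-7-hydroxynonadec-18-en-10-yl stearate) | C=CCCCCCCC[C@@H](OC(=O)CCCCCCCCCCCCCCCCC)[C@H]1C[C@H](O)[C@H](CCCCC)O1 | target

Total step count: 7. Longest linear sequence: 7 steps (1 to 13).

Steps most likely to fail

**Step 7.**
- What may go wrong: oxygen transfer may reach the wrong face of C6=C7 if the neighbouring ester perturbs the vanadate chair. The acid may also promote drift of the acyl group from O10 to O9 before ring closure, which would hand the closure to O10.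
- Fallback: it sets out from 11 and comes back at 12 and then 13. It moves stereocontrol from the substrate to a catalyst and splits the cascade. 11 is epoxidised by the asymmetric epoxidation of Z-homoallylic alcohols with VO(OiPr)3, a C2-symmetric bishydroxamic acid ligand derived from trans-cyclohexane-1,2-diamine (the enantiomer matched to the 1,3-syn sense) and cumene hydroperoxide in toluene. 12 is then isolated and freed from its diastereomer. The ring is closed in a separate operation with pyridinium p-toluenesulfonate in CH2Cl2 at 0 °C, where acyl drift can be followed and stopped.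

**Step 5.**
- What may go wrong: the acetylide may add to the ester. The ester carbonyl may take part in opening the BF3-activated epoxide, which would scramble C9 and move the acyl group. The acyl group may also shift within the O9 alkoxide.
- Fallback: it sets out from 5 and comes back at 10, and it puts the C–C bond formation ahead of the esterification at the price of two silyl groups.
  - 5 is silylated (TESCl, imidazole) to (1S)-1-[(2R)-oxiran-2-yl]dec-9-en-1-yl triethylsilyl ether F1.
  - F1 is opened by 9/BF3·OEt2, with no ester present, to (9R,10S)-10-(triethylsilyloxy)nonadec-18-en-6-yn-9-ol F2.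
  - TBSOTf/2,6-lutidine caps O9 to give (9R,10S)-9-(tert-butyldimethylsilyloxy)-10-(triethylsilyloxy)nonadec-18-en-6-yne F3.
  - Pyridinium p-toluenesulfonate in MeOH removes only the triethylsilyl group to give (9R,10S)-9-(tert-butyldimethylsilyloxy)nonadec-18-en-6-yn-10-ol F4.
  - The Mitsunobu reaction with 6 inverts C10 to give (9R,10R)-9-(tert-butyldimethylsilyloxy)nonadec-18-en-6-yn-10-yl octadecanoate F5.
  - HF·pyridine frees O9 under acidic conditions that do not promote acyl shift and should give 10.

**Step 6.**
- What may go wrong: the terminal alkene may be over-reduced, or Z to E isomerisation may set in once the alkyne is consumed.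
- Fallback: it sets out from 8, uses 7, and comes back at 11. The Z-alkene is made before any other alkene is present.
  - 8 is iodinated (N-iodosuccinimide, AgNO3 cat., acetone) to 1-iodohept-1-yne F6.
  - Hydroboration with Cy2BH and protonolysis with AcOH gives (Z)-1-iodohept-1-ene F7.
  - Iodine–lithium exchange (t-BuLi, 2 equiv, Et2O, −78 °C) gives (Z)-hept-1-enyllithium F8.
  - CuI (0.5 equiv) converts F8 into lithium di[(Z)-hept-1-enyl]cuprate F9.
  - F9 with BF3·OEt2 at −78 °C should open 7 at C8 with retention of the alkene geometry and, after a cold buffered quench, give 11 directly.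

Further compounds
F0 | step 7 | none | none
F1 | step 5 | (1S)-1-[(2R)-oxiran-2-yl]dec-9-en-1-yl triethylsilyl ether | C=CCCCCCCC[C@H](O[Si](CC)(CC)CC)[C@H]1CO1
F2 | step 5 | (9R,10S)-10-(triethylsilyloxy)nonadec-18-en-6-yn-9-ol | C=CCCCCCCC[C@H](O[Si](CC)(CC)CC)[C@H](O)CC#CCCCCC
F3 | step 5 | (9R,10S)-9-(tert-butyldimethylsilyloxy)-10-(triethylsilyloxy)nonadec-18-en-6-yne | C=CCCCCCCC[C@H](O[Si](CC)(CC)CC)[C@H](O[Si](C)(C)C(C)(C)C)CC#CCCCCC
F4 | step 5 | (9R,10S)-9-(tert-butyldimethylsilyloxy)nonadec-18-en-6-yn-10-ol | C=CCCCCCCC[C@H](O)[C@H](O[Si](C)(C)C(C)(C)C)CC#CCCCCC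
F5 | step 5 | (9R,10R)-9-(tert-butyldimethylsilyloxy)nonadec-18-en-6-yn-10-yl octadecanoate | C=CCCCCCCC[C@@H](OC(=O)CCCCCCCCCCCCCCCCC)[C@H](O[Si](C)(C)C(C)(C)C)CC#CCCCCC
F6 | step 6 | 1-iodohept-1-yne | IC#CCCCCC
F7 | step 6 | (Z)-1-iodohept-1-ene | I/C=C\CCCCC
F8 | step 6 | (Z)-hept-1-enyllithium | [Li]/C=C\CCCCC
F9 | step 6 | lithium di[(Z)-hept-1-enyl]cuprate | [Li+].CCCCC/C=C\[Cu-]/C=C\CCCCC
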